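**Plan**
Cuts: (a) the aryl ether bond ArO–CH2, which releases umbelliferone; (b) in one move, the bond from ring carbon C3 (the ring CH) to the first side-chain CH2 together with one C2–CH3 bond of the gem-dimethyl carbon; (c) the C2=C3 alkene of the resulting enone, by metathesis.
Enabling feature: the cyclohexanone ring (C1 = C=O, C2 = CMe2, C3 = CH, C4 = C(OH)CH3, C5, C6) is a reduced p-quinol. C3 is β to the C1 ketone, is bonded directly to carbinol carbon C4, and carries its chain cis to the C4 hydroxyl; the α-carbon C2 is the quaternary carbon.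
Event: the C4 alkoxide of (S)-4-hydroxy-2,4-dimethylcyclohex-2-enone (fragment A) anchors the side-chain Grignard reagent (fragment B) and delivers it to C3 on its own face. The enolate formed at C2 is methylated in the same flask.
Forward order: ring of A by ring-closing metathesis (steps 1–4); B by hydroboration, acetonide formation, oxidative cleavage and iododecarboxylation (steps 5–8); A + B + MeI (step 9); acetonide removal and Mitsunobu etherification with umbelliferone (steps 10–11).
Stereochemistry: ring C4 is bought as (S)-linalool, the side-chain carbinol as (R)-linalool, and ring C3 is relayed from C4 in step 9.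

Key step: step 9

Assumption: (S)-(+)-linalool (coriandrol) and (R)-(−)-linalool (licareol) are both bought in high enantiomeric purity. Because two enantioenriched fragments are joined in step 9, residual minor enantiomers would appear there as a diastereomer that chromatography can remove.

Step 1
Reactants: 1 (S)-(+)-linalool
Product: 3 (5S)-5-ethenyl-5-methyloxolan-2-ol (lactol as anomer mixture), via hydroxy aldehyde 2 (not isolated)
Conditions: O3 (to the fading of Sudan Red 7B), CH2Cl2/MeOH, −78 °C; then Me2S, −78 °C → rt
Reagents that add atoms: ozone, [O-][O+]=O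
Why: Chemoselective ozonolysis: the electron-rich trisubstituted alkene reacts with ozone much faster than the monosubstituted vinyl group, so stopping at the dye end point and reducing with Me2S should give hydroxy aldehyde 2, which closes spontaneously to lactol 3 without touching the tertiary carbinol stereocentre.

Step 2
Reactants: 3 (5S)-5-ethenyl-5-methyloxolan-2-ol
Product: 4 (6S)-2,6-dimethylocta-1,7-diene-3,6-diol (both C3 epimers)
Conditions: isopropenylmagnesium bromide (2.5 equiv), THF, 0 °C → rt; then H2O
Reagents that add atoms: isopropenylmagnesium bromide, CC(=C)[Mg]Br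
Why: Grignard addition to a lactol: the first equivalent deprotonates 3 and opens it to the aldehyde alkoxide, the second adds to the aldehyde, and the new secondary carbinol may form as both epimers because it becomes the ketone carbon in step 4.

Step 3
Reactants: 4 (6S)-2,6-dimethylocta-1,7-diene-3,6-diol
Product: 5 (4S)-2,4-dimethylcyclohex-2-ene-1,4-diol (both C1 epimers)
Conditions: second-generation Grubbs catalyst RuCl2(=CHPh)(PCy3)(H2IMes) (cat.), CH2Cl2 (dilute), reflux
Reagents that add atoms: none
Why: Ring-closing metathesis initiates at the vinyl group and closes the six-membered ring onto the 1,1-disubstituted alkene with loss of ethene, a closure to a trisubstituted cyclohexene that is well precedented for this catalyst and tolerates free allylic hydroxyl groups; no stereocentre is formed or disturbed.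

Step 4
Reactants: 5 (4S)-2,4-dimethylcyclohex-2-ene-1,4-diol
Product: 6 (4S)-4-hydroxy-2,4-dimethylcyclohex-2-en-1-one (fragment A)
Conditions: MnO2 (activated, excess), CH2Cl2, rt
Reagents that add atoms: none
Why: MnO2 allylic oxidation takes only the secondary allylic alcohol, since the tertiary one has no carbinol hydrogen and does not transpose in the absence of chromium oxidants or acid, so both C1 epimers of 5 converge on the single enantiomer 6.

Step 5
Reactants: 7 (R)-(−)-linalool
Product: 9 (3R)-3,7-dimethyloct-6-ene-1,3-diol, via B-alkyl-9-BBN adduct 8 (not isolated)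
Conditions: 9-BBN (1.5 equiv), THF, 0 °C → rt; then aq. NaOH, H2O2, 0 °C → rt
Reagents that add atoms: hydrogen peroxide, OO
Why: Hydroboration–oxidation: the bulky 9-BBN adds to the monosubstituted vinyl group far faster than to the trisubstituted alkene and places boron on the terminal carbon, and oxidation of the carbon–boron bond gives the primary alcohol while the tertiary carbinol centre stays as bought.

Step 6
Reactants: 9 (3R)-3,7-dimethyloct-6-ene-1,3-diol
Product: 10 (4R)-2,2,4-trimethyl-4-(4-methylpent-3-en-1-yl)-1,3-dioxane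
Conditions: 2,2-dimethoxypropane, PPTS (cat.), CH2Cl2, rt
Reagents that add atoms: 2,2-dimethoxypropane, COC(C)(C)OC
Why: Acid-catalysed transketalisation ties the 1,3-diol into a six-membered acetonide, a single base-stable group that masks both hydroxyl groups for the organometallic chemistry of step 9.

Step 7
Reactants: 10 (4R)-2,2,4-trimethyl-4-(4-methylpent-3-en-1-yl)-1,3-dioxane
Product: 12 3-[(4R)-2,2,4-trimethyl-1,3-dioxan-4-yl]propanoic acid, via aldehyde 11 (not isolated)
Conditions: O3, CH2Cl2, −78 °C; Me2S; then NaClO2, NaH2PO4, 2-methyl-2-butene, t-BuOH/H2O, 0 °C → rt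
Reagents that add atoms: ozone, [O-][O+]=O; sodium chlorite, [Na+].[O-]Cl=O
Why: Ozonolysis of the only alkene followed by Pinnick oxidation of the crude aldehyde 11 under phosphate buffer should give the acid, since there is no epimerisable centre and the buffered medium spares the acetonide.

Step 8
Reactants: 12 3-[(4R)-2,2,4-trimethyl-1,3-dioxan-4-yl]propanoic acid
Product: 14 (4S)-4-(2-iodoethyl)-2,2,4-trimethyl-1,3-dioxane (same spatial arrangement and new descriptor because of iodine), via acyl hypoiodite 13 (not isolated)
Conditions: PhI(OAc)2, I2, cyclohexane/CH2Cl2, hν (tungsten lamp), reflux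
Reagents that add atoms: iodine, [I][I]
Why: Hunsdiecker-type iododecarboxylation: PhI(OAc)2 and I2 convert the acid into acyl hypoiodite 13, whose photolysis gives CO2 and a primary alkyl radical that iodine captures very rapidly, so the surplus carbon of linalool leaves and the carbon that will bond to the ring becomes a halide.

Step 9
Reactants: 6 (4S)-4-hydroxy-2,4-dimethylcyclohex-2-en-1-one; 14 (4S)-4-(2-iodoethyl)-2,2,4-trimethyl-1,3-dioxane
Product: 19 (3R,4S)-4-hydroxy-2,2,4-trimethyl-3-{2-[(4R)-2,2,4-trimethyl-1,3-dioxan-4-yl]ethyl}cyclohexan-1-one, via lithium alkoxide 15 (not isolated), via alkyllithium 16 (not isolated), via alkylmagnesium bromide 17 (not isolated), via magnesium enolate 18 (not isolated)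
Conditions: (a) 14 (1.3 equiv), t-BuLi (2.6 equiv), Et2O/pentane, −78 °C; MgBr2·OEt2 (1.4 equiv), −78 → 0 °C; (b) 6, LiHMDS (1.0 equiv), THF, −78 °C; (c) add (b) to (a), −78 → 0 °C; (d) MeI (5 equiv), DMPU, 0 °C → rt; then H2O
Reagents that add atoms: iodomethane, CI
Why: The lithium alkoxide 15 binds the Grignard reagent 17 at oxygen to give an alkoxide-anchored organomagnesium aggregate, which hands its primary alkyl group to the neighbouring enone β-carbon C3 and leaves the regiodefined tetrasubstituted magnesium enolate 18; MeI/DMPU then alkylates 18 at C2 and completes the gem-dimethyl carbon. The closest known reaction types are the ligand-assisted (alkoxide-directed) 1,4-addition of Grignard reagents to 4-hydroxycyclohexa-2,5-dienones and 4-hydroxycyclohex-2-enones, and the tandem conjugate addition–enolate alkylation of 2-methylcyclohex-2-enones. No ring is closed in this step. The only new stereocentre, ring C3, is controlled by the C4 carbinol: delivery from the oxygen-bound metal is possible only on the face that carries the oxygen, so the chain ends cis to OH (3R next to 4S), whereas C2 becomes CMe2 and is not stereogenic and the dioxane centre is a spectator. The step needs 1,4- over 1,2-addition, which the anchoring secures because the carbonyl carbon lies across the ring out of reach of the bound nucleophile, and it needs C- over O-methylation without enolate equilibration, which the hindered tertiary alkoxide, the excess of MeI and the absence of a proton source secure. The acetonide is inert to all the bases used, and the γ-hydroxy ketone formed can undergo neither retro-aldol cleavage nor β-elimination.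

Step 10
Reactants: 19 (3R,4S)-4-hydroxy-2,2,4-trimethyl-3-{2-[(4R)-2,2,4-trimethyl-1,3-dioxan-4-yl]ethyl}cyclohexan-1-one
Product: 20 (3R,4S)-3-[(3R)-3,5-dihydroxy-3-methylpentyl]-4-hydroxy-2,2,4-trimethylcyclohexan-1-one
Conditions: AcOH/THF/H2O, 40 °C
Reagents that add atoms: none
Why: Mild acid-catalysed acetal hydrolysis frees the primary and the tertiary hydroxyl group of the side chain, and under aqueous acetic acid neither tertiary alcohol should ionise nor the γ-hydroxy ketone eliminate.

Step 11
Reactants: 20 (3R,4S)-3-[(3R)-3,5-dihydroxy-3-methylpentyl]-4-hydroxy-2,2,4-trimethylcyclohexan-1-one; 21 umbelliferone (7-hydroxy-2H-chromen-2-one)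
Product: 22 7-{[(3R)-3-hydroxy-5-[(1R,6S)-6-hydroxy-2,2,6-trimethyl-3-oxocyclohexyl]-3-methylpentyl]oxy}-2H-chromen-2-one (target CNP0414652.1)
Conditions: PPh3, DIAD, THF, 0 °C → rt
Reagents that add atoms: none
Why: Mitsunobu etherification: only the primary alcohol forms a reactive alkoxyphosphonium ion, which the acidic phenol of 21 displaces, while the two tertiary alcohols are inert, so the aryl ether forms without protecting groups and without touching a stereocentre.

**Compound list**
1 | (S)-(+)-linalool | C=C[C@@](C)(O)CCC=C(C)C | starting material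
2 | (4S)-4-hydroxy-4-methylhex-5-enal (not isolated) | C=C[C@@](C)(O)CCC=O | intermediate
3 | (5S)-5-ethenyl-5-methyloxolan-2-ol (anomer mixture) | C=C[C@]1(C)CCC(O)O1 | intermediate
4 | (6S)-2,6-dimethylocta-1,7-diene-3,6-diol (C3 epimers) | C=C[C@@](C)(O)CCC(O)C(C)=C | intermediate
5 | (4S)-2,4-dimethylcyclohex-2-ene-1,4-diol (C1 epimers) | CC1=C[C@@](C)(O)CCC1O | intermediate
6 | (4S)-4-hydroxy-2,4-dimethylcyclohex-2-en-1-one | CC1=C[C@@](C)(O)CCC1=O | intermediate
7 | (R)-(−)-linalool | C=C[C@](C)(O)CCC=C(C)C | starting material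
8 | (3S)-1-(9-borabicyclo[3.3.1]nonan-9-yl)-3,7-dimethyloct-6-en-3-ol (not isolated) | C1CC2CCCC(C1)B2CC[C@](C)(O)CCC=C(C)C | intermediate
9 | (3R)-3,7-dimethyloct-6-ene-1,3-diol | OCC[C@](C)(O)CCC=C(C)C | intermediate
10 | (4R)-2,2,4-trimethyl-4-(4-methylpent-3-en-1-yl)-1,3-dioxane | CC1(C)OCC[C@@](C)(CCC=C(C)C)O1 | intermediate
11 | 3-[(4R)-2,2,4-trimethyl-1,3-dioxan-4-yl]propanal (not isolated) | CC1(C)OCC[C@@](C)(CCC=O)O1 | intermediate
12 | 3-[(4R)-2,2,4-trimethyl-1,3-dioxan-4-yl]propanoic acid | CC1(C)OCC[C@@](C)(CCC(=O)O)O1 | intermediate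
13 | acyl hypoiodite of 12 (not isolated) | CC1(C)OCC[C@@](C)(CCC(=O)OI)O1 | intermediate
14 | (4S)-4-(2-iodoethyl)-2,2,4-trimethyl-1,3-dioxane | CC1(C)OCC[C@@](C)(CCI)O1 | intermediate
15 | lithium alkoxide of 6 (not isolated) | CC1=C[C@@](C)(O[Li])CCC1=O | intermediate
16 | 2-(2,2,4-trimethyl-1,3-dioxan-4-yl)ethyllithium (not isolated) | CC1(C)OCC[C@@](C)(CC[Li])O1 | intermediate
17 | 2-(2,2,4-trimethyl-1,3-dioxan-4-yl)ethylmagnesium bromide (not isolated) | CC1(C)OCC[C@@](C)(CC[Mg]Br)O1 | intermediate
18 | bromomagnesium enolate / lithium alkoxide of the 1,4-adduct (not isolated) | CC1=C(O[Mg]Br)CC[C@](C)(O[Li])[C@@H]1CC[C@]2(C)CCOC(C)(C)O2 | intermediate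
19 | (3R,4S)-4-hydroxy-2,2,4-trimethyl-3-{2-[(4R)-2,2,4-trimethyl-1,3-dioxan-4-yl]ethyl}cyclohexan-1-one | CC1(C)C(=O)CC[C@](C)(O)[C@@H]1CC[C@]2(C)CCOC(C)(C)O2 | intermediate
20 | (3R,4S)-3-[(3R)-3,5-dihydroxy-3-methylpentyl]-4-hydroxy-2,2,4-trimethylcyclohexan-1-one | CC1(C)C(=O)CC[C@](C)(O)[C@@H]1CC[C@@](C)(O)CCO | intermediate
21 | umbelliferone (7-hydroxy-2H-chromen-2-one) | Oc1ccc2ccc(=O)oc2c1 | starting material
22 | 7-{[(3R)-3-hydroxy-5-[(1R,6S)-6-hydroxy-2,2,6-trimethyl-3-oxocyclohexyl]-3-methylpentyl]oxy}-2H-chromen-2-one | CC1(C)C(=O)CC[C@](C)(O)[C@@H]1CC[C@@](C)(O)CCOc1ccc2ccc(=O)oc2c1 | target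

Total step count: 11. Longest linear sequence: 7 steps (7 → 22 through steps 5–11). The branch from 1 is equally long (steps 1–4 and 9–11).

**Steps most likely to fail**

Step 9. Unanchored Grignard reagent may attack the carbonyl group directly or enolise the enone. Incomplete anchoring would erode the facial selectivity. Surplus 17 may attack the ketone once methylation has unveiled it.
- The fallback replaces the alkyl carbanion by an alkynyl carbanion and reduces afterwards. Alkoxide-directed 1,4-delivery is best established for this nucleophile class, which has no β-hydrogen and adds sluggishly to a hindered ketone.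
- It sets out from 14 and 6.
- Compound 14 is dehydroiodinated (t-BuOK, THF) to (4S)-4-ethenyl-2,2,4-trimethyl-1,3-dioxane F1.
- Bromination (Br2, CH2Cl2, −78 °C) gives (4S)-4-(1,2-dibromoethyl)-2,2,4-trimethyl-1,3-dioxane F2, and double dehydrobromination (NaNH2, NH3/THF) gives (4S)-4-ethynyl-2,2,4-trimethyl-1,3-dioxane F3.
- EtMgBr (THF) turns F3 into the alkynylmagnesium bromide F4, which is combined with lithium alkoxide 15 as in step 9 to give the alkynyl-substituted magnesium enolate F5.
- MeI/DMPU converts F5 into (3R,4S)-4-hydroxy-2,2,4-trimethyl-3-{[(4S)-2,2,4-trimethyl-1,3-dioxan-4-yl]ethynyl}cyclohexan-1-one F6.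
- Hydrogenation (H2, Pd/C, EtOAc) saturates the triple bond and comes back to the route at 19.

Step 8. The acetonide may be lost to I2/AcOH under irradiation, and hydrogen-atom abstraction may compete with iodine capture of the primary radical.
- The fallback removes the surplus carbon by an ionic enol-ether cleavage instead of a radical decarboxylation.
- It sets out from aldehyde 11, now isolated after the ozonolysis of 10.
- TBSCl/DBU (CH2Cl2, reflux) gives the tert-butyldimethylsilyl enol ether of 11 F7.
- Ozonolysis (O3, CH2Cl2/MeOH, −78 °C) cuts the enol ether double bond to 2-[(4S)-2,2,4-trimethyl-1,3-dioxan-4-yl]acetaldehyde F8.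
- NaBH4 in the same flask reduces F8 to 2-[(4R)-2,2,4-trimethyl-1,3-dioxan-4-yl]ethan-1-ol F9.
- An Appel iodination (I2, PPh3, imidazole, CH2Cl2, 0 °C) comes back to the route at 14.

Step 3. Closure onto the 1,1-disubstituted alkene may be slow, dimerisation through the vinyl group may compete, and ruthenium hydride species may isomerise the allylic alcohols.
- The fallback closes the ring by an intramolecular aldol condensation instead of metathesis.
- It sets out from lactol 3.
- EtMgBr (2.5 equiv, THF) gives (3S)-3-methyloct-1-ene-3,6-diol F10.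
- Dess–Martin periodinane (NaHCO3, CH2Cl2) oxidises the secondary alcohol to (6S)-6-hydroxy-6-methyloct-7-en-3-one F11.
- Ozonolysis of the vinyl group (O3, CH2Cl2, −78 °C; Me2S) gives (2S)-2-hydroxy-2-methyl-5-oxoheptanal F12.
- Piperidinium acetate (toluene, reflux) adds the CH2 of the ethyl ketone to the aldehyde, the only enolisable position that can form a six-membered ring. This gives (4S)-3,4-dihydroxy-2,4-dimethylcyclohexan-1-one F13, which dehydrates and comes back to the route at 6.

**Further compounds**
F1 | step 9 | (4S)-4-ethenyl-2,2,4-trimethyl-1,3-dioxane | CC1(C)OCC[C@@](C)(C=C)O1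
F2 | step 9 | (4S)-4-(1,2-dibromoethyl)-2,2,4-trimethyl-1,3-dioxane (epimers at CHBr) | CC1(C)OCC[C@@](C)(C(Br)CBr)O1
F3 | step 9 | (4S)-4-ethynyl-2,2,4-trimethyl-1,3-dioxane | CC1(C)OCC[C@@](C)(C#C)O1
F4 | step 9 | alkynylmagnesium bromide from F3 | CC1(C)OCC[C@@](C)(C#C[Mg]Br)O1
F5 | step 9 | alkynyl-substituted magnesium enolate | CC1=C(O[Mg]Br)CC[C@](C)(O[Li])[C@@H]1C#C[C@]2(C)CCOC(C)(C)O2
F6 | step 9 | (3R,4S)-4-hydroxy-2,2,4-trimethyl-3-{[(4S)-2,2,4-trimethyl-1,3-dioxan-4-yl]ethynyl}cyclohexan-1-one | CC1(C)C(=O)CC[C@](C)(O)[C@@H]1C#C[C@]2(C)CCOC(C)(C)O2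
F7 | step 8 | tert-butyldimethylsilyl enol ether of 11 (E/Z mixture) | CC1(C)OCC[C@@](C)(CC=CO[Si](C)(C)C(C)(C)C)O1
F8 | step 8 | 2-[(4S)-2,2,4-trimethyl-1,3-dioxan-4-yl]acetaldehyde | CC1(C)OCC[C@@](C)(CC=O)O1
F9 | step 8 | 2-[(4R)-2,2,4-trimethyl-1,3-dioxan-4-yl]ethan-1-ol | CC1(C)OCC[C@@](C)(CCO)O1
F10 | step 3 | (3S)-3-methyloct-1-ene-3,6-diol (C6 epimers) | C=C[C@@](C)(O)CCC(O)CC
F11 | step 3 | (6S)-6-hydroxy-6-methyloct-7-en-3-one | C=C[C@@](C)(O)CCC(=O)CC
F12 | step 3 | (2S)-2-hydroxy-2-methyl-5-oxoheptanal | O=C[C@@](C)(O)CCC(=O)CC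
F13 | step 3 | (4S)-3,4-dihydroxy-2,4-dimethylcyclohexan-1-one (aldol adduct) | CC1C(O)[C@@](C)(O)CCC1=O
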